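**Plan**

1. Chain atoms are numbered C1' (benzylic CH2) to C16' (CH2OH). The hydroquinone is carried as its dimethyl ether, and the chain is cut at C9'–C10' (alkyl–alkenyl), C1'–C2' (benzyl–alkenyl) and C4'–C5' (propargylation of a C5'–C9' enal).
2. The enabling feature is the E-trisubstituted alkene C10'=C11', whose C11' methyl is cis to the C10'–C9' bond and which adjoins the sp3 methylene C9'. It is therefore the syn adduct of Me–metal across a terminal alkyne C10'≡C11', with C9' supplied afterwards as a primary iodide.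
3. Forward: the C5'–C9' enal (from a butynyl silyl ether by carboalumination and hydroxymethylation) is propargylated. A first carboalumination joins C2' to the benzylic chloride of the arene, and C9' is turned into an iodide. A three-component carboalumination/cross-coupling then unites the enyne C10'–C16', Me3Al and the iodide.
4. Stereochemistry: C5' (R) comes from a chiral phosphoric acid-catalysed propargylation. The E alkenes at C2', C6' and C10' come from syn-carboalumination, and the Z alkene C14'=C15' from a Still–Gennari olefination.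
5. Endgame: desilylation, oxidative demethylation to the quinone, dithionite reduction.

Key step: step 16

Remark on the chemistry: in step 7 the (R)-phosphoric acid is assumed to direct the allenylboronate to the Re face of the enal, as this catalyst class does with aryl and alkenyl aldehydes. If the sense proves opposite, the (S)-acid is used.

**Route**

Step 1
Reactants: 1 4-methoxy-2-methylphenol
Product: 2 2-hydroxy-5-methoxy-3-methylbenzaldehyde
Conditions: (CH2O)n, MgCl2, Et3N, MeCN, reflux; aq. HCl work-up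
Reagents that add atoms: paraformaldehyde (as formaldehyde), C=O
Why: Casnati–Skattebøl ortho-formylation, in which the magnesium phenoxide delivers formaldehyde to the only free ortho position and a second equivalent of formaldehyde should oxidise the benzylic alkoxide to the aldehyde.

Step 2
Reactants: 2 2-hydroxy-5-methoxy-3-methylbenzaldehyde
Product: 3 2,5-dimethoxy-3-methylbenzaldehyde
Conditions: MeI, K2CO3, DMF, rt
Reagents that add atoms: iodomethane, CI
Why: Williamson O-methylation of the phenoxide, to which the aldehyde is inert.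

Step 3
Reactants: 3 2,5-dimethoxy-3-methylbenzaldehyde
Product: 4 (2,5-dimethoxy-3-methylphenyl)methanol
Conditions: NaBH4, MeOH, 0 °C
Reagents that add atoms: none
Why: Borohydride reduction of an aryl aldehyde to the benzylic alcohol.

Step 4
Reactants: 4 (2,5-dimethoxy-3-methylphenyl)methanol
Product: 5 1-(chloromethyl)-2,5-dimethoxy-3-methylbenzene
Conditions: SOCl2, CH2Cl2, 0 °C to rt
Reagents that add atoms: thionyl chloride, O=S(Cl)Cl
Why: Deoxychlorination of an electron-rich benzylic alcohol through its chlorosulfite.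

Step 5
Reactants: 6 tert-butyl(but-3-yn-1-yloxy)dimethylsilane
Product: 9 (2E)-5-[(tert-butyldimethylsilyl)oxy]-3-methylpent-2-en-1-ol, via alkenyldimethylalane 7 (not isolated), via lithium alkenylbutyldimethylalanate 8 (not isolated)
Conditions: Me3Al, Cp2ZrCl2 (0.25 equiv), CH2Cl2, rt; volatiles removed; n-BuLi, THF, −78 to 0 °C; (CH2O)n, rt; aq. HCl work-up
Reagents that add atoms: trimethylaluminium, C[Al](C)C; paraformaldehyde (as formaldehyde), C=O
Why: Negishi zirconium-catalysed carboalumination adds Me and Al syn across the terminal alkyne (Me to the internal carbon), and the alanate should be hydroxymethylated with retention, which fixes the E geometry of C6'=C7'.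

Step 6
Reactants: 9 (2E)-5-[(tert-butyldimethylsilyl)oxy]-3-methylpent-2-en-1-ol
Product: 10 (2E)-5-[(tert-butyldimethylsilyl)oxy]-3-methylpent-2-enal
Conditions: MnO2, CH2Cl2, rt
Reagents that add atoms: none
Why: Selective MnO2 oxidation of an allylic alcohol to the enal, which should not disturb the alkene geometry or the silyl ether.

Step 7
Reactants: 10 (2E)-5-[(tert-butyldimethylsilyl)oxy]-3-methylpent-2-enal; 11 4,4,5,5-tetramethyl-2-(propa-1,2-dien-1-yl)-1,3,2-dioxaborolane (allenylboronic acid pinacol ester)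
Product: 13 (4R,5E)-8-[(tert-butyldimethylsilyl)oxy]-6-methyloct-5-en-1-yn-4-ol, via O-pinacolboryl ether 12 (not isolated)
Conditions: (R)-TRIP [(R)-3,3'-bis(2,4,6-triisopropylphenyl)-1,1'-binaphthyl-2,2'-diyl hydrogen phosphate] (10 mol%), 4 Å MS, toluene, 0 °C; aq. NaHCO3 work-up
Reagents that add atoms: none
Why: Chiral phosphoric acid-catalysed propargylation of an aldehyde by an allenylboronate through a closed six-membered SE2' transition state, in which the (R)-acid should direct attack to the Re face of the enal and so set C5' as R.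

Step 8
Reactants: 13 (4R,5E)-8-[(tert-butyldimethylsilyl)oxy]-6-methyloct-5-en-1-yn-4-ol
Product: 14 (4R,5E)-8-[(tert-butyldimethylsilyl)oxy]-4-[(tert-butyldiphenylsilyl)oxy]-6-methyloct-5-en-1-yne
Conditions: TBDPSCl, imidazole, DMF, rt
Reagents that add atoms: tert-butyldiphenylsilyl chloride, CC(C)(C)[Si](Cl)(c1ccccc1)c1ccccc1
Why: Silylation of the secondary alcohol with a group that should survive the later acidic removal of the primary TBS ether.

Step 9
Reactants: 14 (4R,5E)-8-[(tert-butyldimethylsilyl)oxy]-4-[(tert-butyldiphenylsilyl)oxy]-6-methyloct-5-en-1-yne; 5 1-(chloromethyl)-2,5-dimethoxy-3-methylbenzene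
Product: 16 1-[(2E,5R,6E)-9-[(tert-butyldimethylsilyl)oxy]-5-[(tert-butyldiphenylsilyl)oxy]-3,7-dimethylnona-2,6-dien-1-yl]-2,5-dimethoxy-3-methylbenzene, via alkenyldimethylalane 15 (not isolated)
Conditions: Me3Al, Cp2ZrCl2 (0.25 equiv), CH2Cl2, rt; volatiles removed; then 5, NiCl2(PPh3)2 (5 mol%)/n-BuLi (10 mol%), THF, rt
Reagents that add atoms: trimethylaluminium, C[Al](C)C
Why: Syn-carboalumination of the terminal alkyne sets the E alkene C2'=C3', and the alkenylalane should be benzylated with retention under zerovalent nickel catalysis (alkenylalane–benzylic chloride cross-coupling), with silyl and aryl methyl ethers inert.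

Step 10
Reactants: 16 1-[(2E,5R,6E)-9-[(tert-butyldimethylsilyl)oxy]-5-[(tert-butyldiphenylsilyl)oxy]-3,7-dimethylnona-2,6-dien-1-yl]-2,5-dimethoxy-3-methylbenzene
Product: 17 (3E,5R,7E)-5-[(tert-butyldiphenylsilyl)oxy]-9-(2,5-dimethoxy-3-methylphenyl)-3,7-dimethylnona-3,7-dien-1-ol
Conditions: PPTS, MeOH/CH2Cl2, rt
Reagents that add atoms: none
Why: Acid-catalysed methanolysis should cleave the unhindered primary TBS ether much faster than the hindered secondary TBDPS ether.

Step 11
Reactants: 17 (3E,5R,7E)-5-[(tert-butyldiphenylsilyl)oxy]-9-(2,5-dimethoxy-3-methylphenyl)-3,7-dimethylnona-3,7-dien-1-ol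
Product: 18 1-[(2E,5R,6E)-5-[(tert-butyldiphenylsilyl)oxy]-9-iodo-3,7-dimethylnona-2,6-dien-1-yl]-2,5-dimethoxy-3-methylbenzene
Conditions: I2, PPh3, imidazole, CH2Cl2, 0 °C
Reagents that add atoms: iodine, II
Why: Garegg–Samuelsson iodination of a primary alcohol by SN2 displacement of the alkoxyphosphonium ion, which should leave alkenes, silyl ether and arene untouched.

Step 12
Reactants: 19 pent-4-yn-1-ol
Product: 20 pent-4-ynal
Conditions: (COCl)2, DMSO, CH2Cl2, −78 °C; Et3N, −78 °C to rt; used as a solution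
Reagents that add atoms: none
Why: Swern oxidation of a primary alcohol to the aldehyde without touching the alkyne.

Step 13
Reactants: 20 pent-4-ynal; 21 ethyl 2-[bis(2,2,2-trifluoroethoxy)phosphoryl]propanoate
Product: 22 ethyl (2Z)-2-methylhept-2-en-6-ynoate
Conditions: KN(SiMe3)2, 18-crown-6, THF, −78 °C
Reagents that add atoms: none
Why: Still–Gennari olefination, in which the electron-poor phosphonate eliminates rapidly from the kinetic adduct and should give the Z trisubstituted enoate needed for C14'=C15'.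

Step 14
Reactants: 22 ethyl (2Z)-2-methylhept-2-en-6-ynoate
Product: 23 (2Z)-2-methylhept-2-en-6-yn-1-ol
Conditions: i-Bu2AlH, CH2Cl2, −78 °C; aq. KNaC4H4O6 work-up
Reagents that add atoms: none
Why: 1,2-Reduction of the enoate to the allylic alcohol by the aluminium hydride, which should retain the Z geometry.

Step 15
Reactants: 23 (2Z)-2-methylhept-2-en-6-yn-1-ol
Product: 24 tert-butyldimethyl{[(2Z)-2-methylhept-2-en-6-yn-1-yl]oxy}silane
Conditions: TBSCl, imidazole, CH2Cl2, rt
Reagents that add atoms: tert-butyldimethylsilyl chloride, CC(C)(C)[Si](C)(C)Cl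
Why: Standard silylation of a primary alcohol, so that no acidic proton meets the organometallic reagents of the next step.

Step 16
Reactants: 24 tert-butyldimethyl{[(2Z)-2-methylhept-2-en-6-yn-1-yl]oxy}silane (1.5 equiv); 18 1-[(2E,5R,6E)-5-[(tert-butyldiphenylsilyl)oxy]-9-iodo-3,7-dimethylnona-2,6-dien-1-yl]-2,5-dimethoxy-3-methylbenzene
Product: 27 1-[(2E,5R,6E,10E,14Z)-16-[(tert-butyldimethylsilyl)oxy]-5-[(tert-butyldiphenylsilyl)oxy]-3,7,11,15-tetramethylhexadeca-2,6,10,14-tetraen-1-yl]-2,5-dimethoxy-3-methylbenzene, via alkenyldimethylalane 25 (not isolated), via alkenylzinc chloride 26 (not isolated)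
Conditions: Me3Al, Cp2ZrCl2 (0.25 equiv), CH2Cl2, 0 °C to rt; volatiles removed; ZnCl2, THF, 0 °C; then 18, Pd2(dba)3 (2 mol%), PCyp3 (tricyclopentylphosphine, 8 mol%), N-methylimidazole, THF/NMP, 60–80 °C
Reagents that add atoms: trimethylaluminium, C[Al](C)C
Why: Proposed new method: zirconium-catalysed syn-methylalumination of the terminal alkyne of 24 places Me on C11' and Al on C10' (alkenylalane 25), Al-to-Zn exchange gives alkenylzinc chloride 26, and a zerovalent palladium/PCyp3 catalyst joins C10' to C9' of iodide 18 by SN2-type oxidative addition, transmetalation and reductive elimination. The closest known reaction types are the one-flask carboalumination/cross-coupling of alkenylalanes with aryl, alkenyl and benzylic halides (as in step 9) and the Negishi coupling of alkenylzinc halides with unactivated primary alkyl iodides under palladium/trialkylphosphine catalysis; what is new is their union in one operation on a homoallylic iodide. No ring is closed and no stereocentre is formed; the E geometry of C10'=C11' follows from syn addition across the alkyne and retention in both metal exchanges and in reductive elimination, while C5' and the Z alkene C14'=C15' are remote and should stay untouched. The step needs regioselective carbometalation, secured by the terminal alkyne (Al on the unsubstituted carbon); transfer of the alkenyl group in preference to the methyl groups on aluminium, secured by the faster transmetalation of sp2 carbon and by removing excess Me3Al before the coupling; and coupling faster than β-hydride elimination towards a conjugated C6'–C9' diene, secured by the bulky electron-rich phosphine with N-methylimidazole.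

Step 17
Reactants: 27 1-[(2E,5R,6E,10E,14Z)-16-[(tert-butyldimethylsilyl)oxy]-5-[(tert-butyldiphenylsilyl)oxy]-3,7,11,15-tetramethylhexadeca-2,6,10,14-tetraen-1-yl]-2,5-dimethoxy-3-methylbenzene
Product: 28 (2Z,6E,10E,12R,14E)-16-(2,5-dimethoxy-3-methylphenyl)-2,6,10,14-tetramethylhexadeca-2,6,10,14-tetraene-1,12-diol
Conditions: Bu4NF, THF, rt
Reagents that add atoms: none
Why: Fluoride-mediated cleavage of both silyl ethers, driven by Si–F bond formation, which should not affect alkenes or aryl methyl ethers.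

Step 18
Reactants: 28 (2Z,6E,10E,12R,14E)-16-(2,5-dimethoxy-3-methylphenyl)-2,6,10,14-tetramethylhexadeca-2,6,10,14-tetraene-1,12-diol
Product: 29 2-[(2E,5R,6E,10E,14Z)-5,16-dihydroxy-3,7,11,15-tetramethylhexadeca-2,6,10,14-tetraen-1-yl]-6-methylcyclohexa-2,5-diene-1,4-dione
Conditions: (NH4)2Ce(NO3)6, MeCN/H2O, 0 °C, short reaction time
Reagents that add atoms: water, O
Why: Oxidative demethylation of a 1,4-dimethoxyarene by single-electron oxidation, with water supplying the quinone oxygens, under which isolated trisubstituted alkenes and alcohols should not be oxidised.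

Step 19
Reactants: 29 2-[(2E,5R,6E,10E,14Z)-5,16-dihydroxy-3,7,11,15-tetramethylhexadeca-2,6,10,14-tetraen-1-yl]-6-methylcyclohexa-2,5-diene-1,4-dione
Product: 30 2-[(2E,5R,6E,10E,14Z)-5,16-dihydroxy-3,7,11,15-tetramethylhexadeca-2,6,10,14-tetraen-1-yl]-6-methylbenzene-1,4-diol
Conditions: Na2S2O4, THF/H2O, rt, argon
Reagents that add atoms: none
Why: Two-electron reduction of the benzoquinone to the hydroquinone by dithionite, which should leave the rest of the molecule unchanged.

**Compound list**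

1 | 4-methoxy-2-methylphenol | Cc1cc(OC)ccc1O | starting material
2 | 2-hydroxy-5-methoxy-3-methylbenzaldehyde | COc1cc(C)c(O)c(C=O)c1 | intermediate
3 | 2,5-dimethoxy-3-methylbenzaldehyde | COc1cc(C)c(OC)c(C=O)c1 | intermediate
4 | (2,5-dimethoxy-3-methylphenyl)methanol | COc1cc(C)c(OC)c(CO)c1 | intermediate
5 | 1-(chloromethyl)-2,5-dimethoxy-3-methylbenzene | COc1cc(C)c(OC)c(CCl)c1 | intermediate
6 | tert-butyl(but-3-yn-1-yloxy)dimethylsilane | C#CCCO[Si](C)(C)C(C)(C)C | starting material
7 | {(1E)-4-[(tert-butyldimethylsilyl)oxy]-2-methylbut-1-en-1-yl}dimethylalane | C[Al](C)/C=C(\C)CCO[Si](C)(C)C(C)(C)C | intermediate (not isolated)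
8 | lithium butyl{(1E)-4-[(tert-butyldimethylsilyl)oxy]-2-methylbut-1-en-1-yl}dimethylalanate | [Li+].CCCC[Al-](C)(C)/C=C(\C)CCO[Si](C)(C)C(C)(C)C | intermediate (not isolated)
9 | (2E)-5-[(tert-butyldimethylsilyl)oxy]-3-methylpent-2-en-1-ol | OC/C=C(\C)CCO[Si](C)(C)C(C)(C)C | intermediate
10 | (2E)-5-[(tert-butyldimethylsilyl)oxy]-3-methylpent-2-enal | O=C/C=C(\C)CCO[Si](C)(C)C(C)(C)C | intermediate
11 | 4,4,5,5-tetramethyl-2-(propa-1,2-dien-1-yl)-1,3,2-dioxaborolane | C=C=CB1OC(C)(C)C(C)(C)O1 | starting material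
12 | O-pinacolboryl ether of 13 | C#CC[C@@H](OB1OC(C)(C)C(C)(C)O1)/C=C(\C)CCO[Si](C)(C)C(C)(C)C | intermediate (not isolated)
13 | (4R,5E)-8-[(tert-butyldimethylsilyl)oxy]-6-methyloct-5-en-1-yn-4-ol | C#CC[C@@H](O)/C=C(\C)CCO[Si](C)(C)C(C)(C)C | intermediate
14 | (4R,5E)-8-[(tert-butyldimethylsilyl)oxy]-4-[(tert-butyldiphenylsilyl)oxy]-6-methyloct-5-en-1-yne | C#CC[C@@H](O[Si](c1ccccc1)(c1ccccc1)C(C)(C)C)/C=C(\C)CCO[Si](C)(C)C(C)(C)C | intermediate
15 | {(1E,4R,5E)-8-[(tert-butyldimethylsilyl)oxy]-4-[(tert-butyldiphenylsilyl)oxy]-2,6-dimethylocta-1,5-dien-1-yl}dimethylalane | C[Al](C)/C=C(\C)C[C@@H](O[Si](c1ccccc1)(c1ccccc1)C(C)(C)C)/C=C(\C)CCO[Si](C)(C)C(C)(C)C | intermediate (not isolated)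
16 | 1-[(2E,5R,6E)-9-[(tert-butyldimethylsilyl)oxy]-5-[(tert-butyldiphenylsilyl)oxy]-3,7-dimethylnona-2,6-dien-1-yl]-2,5-dimethoxy-3-methylbenzene | COc1cc(C)c(OC)c(C/C=C(\C)C[C@@H](O[Si](c2ccccc2)(c2ccccc2)C(C)(C)C)/C=C(\C)CCO[Si](C)(C)C(C)(C)C)c1 | intermediate
17 | (3E,5R,7E)-5-[(tert-butyldiphenylsilyl)oxy]-9-(2,5-dimethoxy-3-methylphenyl)-3,7-dimethylnona-3,7-dien-1-ol | COc1cc(C)c(OC)c(C/C=C(\C)C[C@@H](O[Si](c2ccccc2)(c2ccccc2)C(C)(C)C)/C=C(\C)CCO)c1 | intermediate
18 | 1-[(2E,5R,6E)-5-[(tert-butyldiphenylsilyl)oxy]-9-iodo-3,7-dimethylnona-2,6-dien-1-yl]-2,5-dimethoxy-3-methylbenzene | COc1cc(C)c(OC)c(C/C=C(\C)C[C@@H](O[Si](c2ccccc2)(c2ccccc2)C(C)(C)C)/C=C(\C)CCI)c1 | intermediate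
19 | pent-4-yn-1-ol | C#CCCCO | starting material
20 | pent-4-ynal | C#CCCC=O | intermediate
21 | ethyl 2-[bis(2,2,2-trifluoroethoxy)phosphoryl]propanoate | CCOC(=O)C(C)P(=O)(OCC(F)(F)F)OCC(F)(F)F | starting material
22 | ethyl (2Z)-2-methylhept-2-en-6-ynoate | CCOC(=O)/C(C)=C\CCC#C | intermediate
23 | (2Z)-2-methylhept-2-en-6-yn-1-ol | OC/C(C)=C\CCC#C | intermediate
24 | tert-butyldimethyl{[(2Z)-2-methylhept-2-en-6-yn-1-yl]oxy}silane | CC(C)(C)[Si](C)(C)OC/C(C)=C\CCC#C | intermediate
25 | {(1E,5Z)-7-[(tert-butyldimethylsilyl)oxy]-2,6-dimethylhepta-1,5-dien-1-yl}dimethylalane | C[Al](C)/C=C(\C)CC/C=C(/C)CO[Si](C)(C)C(C)(C)C | intermediate (not isolated)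
26 | {(1E,5Z)-7-[(tert-butyldimethylsilyl)oxy]-2,6-dimethylhepta-1,5-dien-1-yl}zinc chloride | Cl[Zn]/C=C(\C)CC/C=C(/C)CO[Si](C)(C)C(C)(C)C | intermediate (not isolated)
27 | 1-[(2E,5R,6E,10E,14Z)-16-[(tert-butyldimethylsilyl)oxy]-5-[(tert-butyldiphenylsilyl)oxy]-3,7,11,15-tetramethylhexadeca-2,6,10,14-tetraen-1-yl]-2,5-dimethoxy-3-methylbenzene | COc1cc(C)c(OC)c(C/C=C(\C)C[C@@H](O[Si](c2ccccc2)(c2ccccc2)C(C)(C)C)/C=C(\C)CC/C=C(\C)CC/C=C(/C)CO[Si](C)(C)C(C)(C)C)c1 | intermediate
28 | (2Z,6E,10E,12R,14E)-16-(2,5-dimethoxy-3-methylphenyl)-2,6,10,14-tetramethylhexadeca-2,6,10,14-tetraene-1,12-diol | COc1cc(C)c(OC)c(C/C=C(\C)C[C@@H](O)/C=C(\C)CC/C=C(\C)CC/C=C(/C)CO)c1 | intermediate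
29 | 2-[(2E,5R,6E,10E,14Z)-5,16-dihydroxy-3,7,11,15-tetramethylhexadeca-2,6,10,14-tetraen-1-yl]-6-methylcyclohexa-2,5-diene-1,4-dione | CC1=CC(=O)C=C(C/C=C(\C)C[C@@H](O)/C=C(\C)CC/C=C(\C)CC/C=C(/C)CO)C1=O | intermediate
30 | 2-[(2E,5R,6E,10E,14Z)-5,16-dihydroxy-3,7,11,15-tetramethylhexadeca-2,6,10,14-tetraen-1-yl]-6-methylbenzene-1,4-diol | Cc1cc(O)cc(C/C=C(\C)C[C@@H](O)/C=C(\C)CC/C=C(\C)CC/C=C(/C)CO)c1O | target

**Step count**

Total: 19 steps. Longest linear sequence: 11 steps (6 to 30 through steps 5–11 and 16–19; the arene branch from 1 through steps 1–4, 9–11 and 16–19 is equally long).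

**Steps most likely to fail**

1. Step 16 (Proposed new method). The alkylpalladium intermediate may undergo β-hydride elimination towards the conjugated diene, a methyl group may be transferred instead of the alkenyl group, or oxidative addition into the homoallylic iodide may be too slow. The fallback uses known chemistry; it sets out from 24 and 18 and comes back to the route at 27. Compound 24 is carboaluminated as in step 16, and alkenylalane 25 is quenched with I2 (THF, −30 °C) to give tert-butyl{[(2Z,6E)-7-iodo-2,6-dimethylhepta-2,6-dien-1-yl]oxy}dimethylsilane F1. Iodide 18 is converted with zinc dust and LiCl (THF, 40 °C) into [(3E,5R,7E)-5-[(tert-butyldiphenylsilyl)oxy]-9-(2,5-dimethoxy-3-methylphenyl)-3,7-dimethylnona-3,7-dien-1-yl]zinc iodide F2. Negishi alkyl–alkenyl coupling of the two with Pd(PPh3)4 in THF at rt should give 27 with retention of the E geometry.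

2. Step 7. Facial selectivity may be insufficient on a β,β-disubstituted enal, and some allenyl isomer may form. The fallback sets out from 10 and comes back at 13. Barbier propargylation (propargyl bromide, zinc dust, THF/aq. NH4Cl) gives racemic (5E)-8-[(tert-butyldimethylsilyl)oxy]-6-methyloct-5-en-1-yn-4-ol F3. Sharpless kinetic resolution (Ti(OiPr)4, L-(+)-diisopropyl tartrate, t-BuOOH ca. 0.6 equiv, 4 Å MS, CH2Cl2, −20 °C) should epoxidise the S enantiomer to (1S)-1-[(2R,3R)-3-{2-[(tert-butyldimethylsilyl)oxy]ethyl}-3-methyloxiran-2-yl]but-3-yn-1-ol F4 and leave 13, which is separated by chromatography. The methyl group cis to the carbinol may lower the rate ratio, so conversion is taken past one half.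

3. Step 18. The acidic oxidant may ionise or transpose the free C5' allylic alcohol, or over-oxidise the polyene diol. The fallback sets out from 27 and comes back at 30, with the order of events changed so that no free allylic alcohol meets the oxidant. Compound 27 is oxidised with (NH4)2Ce(NO3)6 (MeCN/H2O, 0 °C) to 2-[(2E,5R,6E,10E,14Z)-16-[(tert-butyldimethylsilyl)oxy]-5-[(tert-butyldiphenylsilyl)oxy]-3,7,11,15-tetramethylhexadeca-2,6,10,14-tetraen-1-yl]-6-methylcyclohexa-2,5-diene-1,4-dione F5. Reduction with Na2S2O4 gives 2-[(2E,5R,6E,10E,14Z)-16-[(tert-butyldimethylsilyl)oxy]-5-[(tert-butyldiphenylsilyl)oxy]-3,7,11,15-tetramethylhexadeca-2,6,10,14-tetraen-1-yl]-6-methylbenzene-1,4-diol F6. Buffered fluoride (Bu4NF/AcOH, THF, argon) then removes both silyl groups to give 30.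

Further compounds
F1 | step 16 | tert-butyl{[(2Z,6E)-7-iodo-2,6-dimethylhepta-2,6-dien-1-yl]oxy}dimethylsilane | I/C=C(\C)CC/C=C(/C)CO[Si](C)(C)C(C)(C)C
F2 | step 16 | [(3E,5R,7E)-5-[(tert-butyldiphenylsilyl)oxy]-9-(2,5-dimethoxy-3-methylphenyl)-3,7-dimethylnona-3,7-dien-1-yl]zinc iodide | COc1cc(C)c(OC)c(C/C=C(\C)C[C@@H](O[Si](c2ccccc2)(c2ccccc2)C(C)(C)C)/C=C(\C)CC[Zn]I)c1
F3 | step 7 | racemic (5E)-8-[(tert-butyldimethylsilyl)oxy]-6-methyloct-5-en-1-yn-4-ol | C#CCC(O)/C=C(\C)CCO[Si](C)(C)C(C)(C)C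
F4 | step 7 | (1S)-1-[(2R,3R)-3-{2-[(tert-butyldimethylsilyl)oxy]ethyl}-3-methyloxiran-2-yl]but-3-yn-1-ol | C#CC[C@H](O)[C@H]1O[C@]1(C)CCO[Si](C)(C)C(C)(C)C
F5 | step 18 | 2-[(2E,5R,6E,10E,14Z)-16-[(tert-butyldimethylsilyl)oxy]-5-[(tert-butyldiphenylsilyl)oxy]-3,7,11,15-tetramethylhexadeca-2,6,10,14-tetraen-1-yl]-6-methylcyclohexa-2,5-diene-1,4-dione | CC1=CC(=O)C=C(C/C=C(\C)C[C@@H](O[Si](c2ccccc2)(c2ccccc2)C(C)(C)C)/C=C(\C)CC/C=C(\C)CC/C=C(/C)CO[Si](C)(C)C(C)(C)C)C1=O
F6 | step 18 | 2-[(2E,5R,6E,10E,14Z)-16-[(tert-butyldimethylsilyl)oxy]-5-[(tert-butyldiphenylsilyl)oxy]-3,7,11,15-tetramethylhexadeca-2,6,10,14-tetraen-1-yl]-6-methylbenzene-1,4-diol | Cc1cc(O)cc(C/C=C(\C)C[C@@H](O[Si](c2ccccc2)(c2ccccc2)C(C)(C)C)/C=C(\C)CC/C=C(\C)CC/C=C(/C)CO[Si](C)(C)C(C)(C)C)c1O
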